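The runs are simulated with made-up constants; noise was put on by code.

At one temperature, isomerisation cannot carry the share of target, meaning target over target plus isomer of the product, below the value at which the two balance, and in the proposed steps the isomer comes from target, so fresh target starts at full share and ages downward.

| flask | starting material | partner A | partner B | protic impurity | temperature | remark | time |
|---|---|---|---|---|---|---|---|
| south-west | 20 mM | 2.8 equiv | 2.5 equiv | 20 mM | 65 °C | run made earlier |  |
| west | 20 mM | 4.4 equiv | 2.5 equiv | 20 mM | 90 °C | run made earlier |  |
| gamma | 20 mM | 2.00 equiv | 2.50 equiv | 20.0 mM | 110 °C |  | 20 min |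
| alpha | 20 mM | 2.00 equiv | 2.50 equiv | 20.0 mM | 70 °C |  | 20 min |
| theta | 20 mM | 2.00 equiv | 2.50 equiv | 20.0 mM | 90 °C |  | 20 min |
| beta | 20 mM | 2.00 equiv | 2.50 equiv | 20.0 mM |  | at 110 °C until 6.0 min, from then on at 70 °C | 20 min |

| run | time / min | target / % | isomer of the product / % |
|---|---|---|---|
| south-west | 20.0 | 18 | 7 |
| south-west | 40.0 | 20 | 17 |
| south-west | 60.0 | 17 | 22 |
| south-west | 80.0 | 20 | 31 |
| south-west | 90.0 | 18 | 36 |
| south-west | 120 | 20 | 39 |
| west | 2.50 | 8 | 1 |
| west | 6.00 | 4 | 8 |
| west | 10.0 | 9 | 15 |
| west | 15.0 | 9 | 15 |
| west | 25.0 | 5 | 18 |
| west | 30.0 | 7 | 19 |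

(each reading ± 2 percentage points)

- steps that have been proposed: starting material + partner B -> open intermediate; partner B + partner A -> second intermediate; open intermediate + second intermediate -> target; partner A + protic impurity -> quenched reagent; second intermediate -> side product; target <-> isomer of the product

- which flask leads in share of target in all that became target or isomer of the product ("all alike" within 1.5 percentage points) (gamma / alpha / theta / beta / all alike)
- share of target in all that became target or isomer of the product, gamma
- share of target in all that became target or isomer of the product, alpha
- share of target in all that became target or isomer of the product, theta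
- share of target in all that became target or isomer of the product, beta

An even split would be the zero of the scale, and the west run shows how far the balance lies from it at 90 °C. Pooling its last 3 readings gives, as a reading, the floor, the thermodynamic share at that temperature, which I carry to the other temperatures as an assumption:

floor = 28.8%, which is 21 percentage points below the even split.

Now call u the unaged fraction, the part of the way from the floor up to full share that a flask still holds. Product made at a steady pace has a mean age of half the elapsed time, so with λ as the relaxation rate I use a hand rule:

u = (share − floor)/(1 − floor) ≈ 1/(1 + λt/2)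

The south-west run at 20.0 min reads a share of 72.0%, which gives, with the scatter of that reading:

u = 0.607, so λ = 0.0648 min⁻¹ at 65 °C

Going to 70 °C for alpha, I take the usual doubling per 10 degrees, a factor of 1.41:

λt = 1.83, u = 0.522, alpha's share = 65.9%

The weak link is that single reading, so you should test it on the next one. The south-west run at 40.0 min has a share of 54.1%, which gives λ = 0.0908 min⁻¹, faster than the first value, and carried to alpha it gives 59.9%. Alpha stops at the same time as the first reading, so I commit to 65.9% with 59.9% as the lower edge, and I put gamma, theta and beta near the floor, leaving alpha in front: kinetic against thermodynamic control.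

The forecast names alpha, with 29% for gamma, 58% for alpha, 28% for theta and 31% for beta, calling alpha “still kinetic at 20 min”, and its alpha figure lies below mine.

The flasks give 68.3% for alpha, which leads, with 36.5% for gamma, 32.5% for theta and 31.2% for beta.

    starting material + partner B → open intermediate (k = 0.992 M⁻¹ min⁻¹, Ea = 58.0 kJ mol⁻¹)
    partner B + partner A → second intermediate (k = 3.01 M⁻¹ min⁻¹, Ea = 63.0 kJ mol⁻¹)
    open intermediate + second intermediate → target (k = 6.93 M⁻¹ min⁻¹, Ea = 50.0 kJ mol⁻¹)
    partner A + protic impurity → quenched reagent (k = 68.9 M⁻¹ min⁻¹, Ea = 39.0 kJ mol⁻¹)
    second intermediate → side product (k = 0.0352 min⁻¹, Ea = 91.0 kJ mol⁻¹)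
    target ⇌ isomer of the product (K = 2.80, k = 0.0548 min⁻¹, Ea = 103 kJ mol⁻¹, ΔH = −13.0 kJ mol⁻¹)
    (constants at 70 °C)

In alpha, target and isomer relax by their own step, both ways together, with a half-life of 9.32 min, so the 20 min span 2.15 half-lives. Measured from the floor read at 90 °C, alpha keeps u = 0.555. The same flask at 85 °C ends at 34.7%, which is u = 0.0829.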